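## Retrosynthetic overview

1. Target 28 ⇐ alcohol 27 (acetylation) ⇐ allyl oxocane 23; the E-enyne is built late from the allyl group by cross-metathesis and Colvin homologation.
2. Key step: oxocane 23 ⇐ cis-2,5-disubstituted oxolane 20. A C6 triflate is captured by the ring oxygen to give a 1-oxoniabicyclo[3.3.0]octane, and chloride opens it at the ring-fusion carbon C9, setting C6, C9 and the eight-membered ring in one flask.
3. Chlorohydrin side chain of 20 ⇐ aldehyde 17 by enamine α-chlorination (C7) and Brown allylation (C6).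
4. Oxolane 12 ⇐ Z-alkene ether 10 by cis-selective bromoetherification (C12, C13).
5. 10 ⇐ 2-deoxy-D-ribose (C9, C10) and a propylidene Wittig reagent. Ring order: oxolane, then bicyclic oxonium (second five-membered ring), then oxocane.

Assumption: positions are cited with the natural-product numbering (C1 = alkyne CH, ring oxygen between C6 and C12). The SMILES is read as (3E,6S,7S,9S,10S,12R,13R), so the two substituents flanking the ring oxygen are trans.

Abbreviations in names: TBS = tert-butyldimethylsilyl; DCB = 2,6-dichlorobenzyl; Ipc = isopinocampheyl.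

## Route

Step 1
Reactants: 1 2-deoxy-D-ribose
Product: 2 2-deoxy-D-ribono-1,4-lactone, (4S,5R)-4-hydroxy-5-(hydroxymethyl)oxolan-2-one
Conditions: Br2, H2O, rt, 4 d
Reagents that add atoms: none
Why: Aldose-to-aldonolactone oxidation with bromine water turns the hemiacetal carbon into the lactone carbonyl and leaves untouched the two carbinol centres that become C10 (S) and C9 (R).

Step 2
Reactants: 2 2-deoxy-D-ribono-1,4-lactone
Product: 3 (4S,5R)-4-(TBS-oxy)-5-[(TBS-oxy)methyl]oxolan-2-one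
Conditions: TBSCl, imidazole, DMF, rt
Reagents that add atoms: tert-butyldimethylsilyl chloride, CC(C)(C)[Si](C)(C)Cl
Why: Standard imidazole-mediated silylation protects both hydroxyls, so that only the lactone ring oxygen is freed in step 4.

Step 3
Reactants: 3 bis-silyl lactone
Product: 4 (4S,5R)-4-(TBS-oxy)-5-[(TBS-oxy)methyl]oxolan-2-ol (anomer mixture)
Conditions: i-Bu2AlH, CH2Cl2, −78 °C; aq. potassium sodium tartrate
Reagents that add atoms: none
Why: Low-temperature i-Bu2AlH half-reduction of a γ-lactone stops at the lactol.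

Step 4
Reactants: 4 lactol; 5 propyl(triphenyl)phosphonium bromide
Product: 6 (2R,3S,5Z)-1,3-bis(TBS-oxy)oct-5-en-2-ol
Conditions: 5, KN(SiMe3)2, THF, −78 → 0 °C
Reagents that add atoms: none
Why: Wittig olefination of the open hydroxy-aldehyde form with a non-stabilised ylide under salt-free conditions is Z-selective and frees only the former ring oxygen as the C9 hydroxyl, the low temperature limiting 1,2-silyl migration.

Step 5
Reactants: 7 (2,6-dichlorophenyl)methanol; 8 trichloroacetonitrile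
Product: 9 (2,6-dichlorophenyl)methyl 2,2,2-trichloroethanimidate
Conditions: DBU (cat.), CH2Cl2, 0 °C
Reagents that add atoms: none
Why: Base-catalysed addition of the benzylic alcohol to trichloroacetonitrile gives the trichloroacetimidate alkylating agent.

Step 6
Reactants: 6 alkenol; 9 DCB trichloroacetimidate
Product: 10 (2R,3S,5Z)-1,3-bis(TBS-oxy)-2-(DCB-oxy)oct-5-ene
Conditions: CF3SO3H (cat.), CH2Cl2–cyclohexane, 0 °C
Reagents that add atoms: none
Why: Acid-catalysed trichloroacetimidate O-benzylation etherifies the hindered secondary alcohol without base, so no silyl migration can occur.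

Step 7
Reactants: 10 DCB ether
Product: 12 (2R,3S,5R)-5-[(1R)-1-bromopropyl]-3-(TBS-oxy)-2-[(TBS-oxy)methyl]oxolane, via O-benzylated oxolanium ion 11 (not isolated)
Conditions: NBS, MeCN, −20 °C → rt
Reagents that add atoms: N-bromosuccinimide, O=C1CCC(=O)N1Br
Why: Bartlett-type haloetherification with a benzylic ether oxygen as nucleophile: 5-exo anti addition of O and Br across the Z-alkene, with the bulky DCB group on the oxolanium oxygen sitting trans to both flanking substituents, gives the 2,5-cis ring and hence (12R,13R) before succinimide removes the benzyl group.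

Step 8
Reactants: 12 bis-silyl bromo-oxolane
Product: 13 [(2R,3S,5R)-5-[(1R)-1-bromopropyl]-3-(TBS-oxy)oxolan-2-yl]methanol
Conditions: CF3CO2H/H2O/THF (1:1:4), 0 °C
Reagents that add atoms: none
Why: Primary silyl ethers hydrolyse much faster than secondary ones in aqueous acid (the selective 5'-desilylation used for nucleosides), which frees only the C8 hydroxyl.

Step 9
Reactants: 13 primary alcohol; 14 acetonitrile
Product: 16 3-[(2R,3S,5R)-5-[(1R)-1-bromopropyl]-3-(TBS-oxy)oxolan-2-yl]propanenitrile, via primary triflate 15 (not isolated)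
Conditions: Tf2O, 2,6-lutidine, CH2Cl2, −78 °C; crude triflate added to LiCH2CN (14, n-BuLi), THF, −78 °C
Reagents that add atoms: none
Why: Triflation followed by SN2 alkylation of lithiated acetonitrile adds C7 and C6 at a primary carbon without touching any stereocentre.

Step 10
Reactants: 16 nitrile
Product: 17 3-[(2R,3S,5R)-5-[(1R)-1-bromopropyl]-3-(TBS-oxy)oxolan-2-yl]propanal
Conditions: i-Bu2AlH, CH2Cl2, −78 °C; then aq. tartaric acid
Reagents that add atoms: water, O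
Why: i-Bu2AlH adds once to the nitrile and hydrolysis of the aluminium imine gives the C6 aldehyde.

Step 11
Reactants: 17 aldehyde; 18 (−)-B-allyldiisopinocampheylborane (Ipc groups from (−)-α-pinene)
Product: 20 (2S,3R)-1-[(2R,3S,5R)-5-[(1R)-1-bromopropyl]-3-(TBS-oxy)oxolan-2-yl]-2-chlorohex-5-en-3-ol, via α-chloroaldehyde 19 (not isolated)
Conditions: (2R,5R)-2,5-diphenylpyrrolidine (10 mol %), NCS, CH2Cl2, 0 °C; pentane, filter; then 18, Et2O, −78 °C; then NaHCO3, H2O2, 0 °C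
Reagents that add atoms: N-chlorosuccinimide, O=C1CCC(=O)N1Cl
Why: Enamine-catalysed α-chlorination sets C7 (S) under catalyst control (the enantiomeric catalyst would give the epimer), and reagent-controlled Brown allylboration of the crude α-chloroaldehyde, which is also the Cornforth-favoured 1,2-anti addition, sets C6 (R).

Step 12
Reactants: 20 chlorohydrin
Product: 23 (2S,3S,5S,6S,8R)-8-[(1R)-1-bromopropyl]-3,5-dichloro-2-(prop-2-en-1-yl)-6-(TBS-oxy)oxocane, via secondary triflate 21 (not isolated), via bicyclic oxonium triflate 22 (not isolated)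
Conditions: Tf2O, 2,6-di-tert-butyl-4-methylpyridine, CH2Cl2, −78 → 0 °C; then n-Bu4NCl, −40 → 0 °C
Reagents that add atoms: tetrabutylammonium chloride, CCCC[N+](CCCC)(CCCC)CCCC.[Cl-]
Why: Proposed new method: the C6 triflate is displaced with inversion by the oxolane oxygen (5-exo-tet ether participation) to give a cis-fused 1-oxoniabicyclo[3.3.0]octane in which C6 and C12 each carry a β-halogen (and C12 a branched neighbour), so chloride should open it by SN2 at the ring-fusion carbon C9 (β-silyloxy only) with inversion, turning the two five-membered rings into the oxocane and setting C6 (S), C9 (S) and the trans relation across the ring oxygen from centres that are already fixed; the closest known reaction types are transannular ether participation in oxocan-5-yl sulfonate solvolysis and the bromonium-induced ring-expanding etherification of tetrahydrofurans through the same kind of bicyclic oxonium ion.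

Step 13
Reactants: 23 allyl oxocane; 24 (E)-but-2-enal (crotonaldehyde)
Product: 25 (2E)-4-[(2S,3S,5S,6S,8R)-8-[(1R)-1-bromopropyl]-3,5-dichloro-6-(TBS-oxy)oxocan-2-yl]but-2-enal
Conditions: 24 (5 equiv), second-generation Hoveyda–Grubbs catalyst RuCl2(H2IMes)(=CH-C6H4-2-O-i-Pr) (5 mol %), CH2Cl2, 40 °C
Reagents that add atoms: none
Why: Olefin cross-metathesis of the terminal alkene with excess crotonaldehyde gives the conjugated enal with high E selectivity.

Step 14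
Reactants: 25 enal
Product: 26 (2S,3S,5S,6S,8R)-8-[(1R)-1-bromopropyl]-3,5-dichloro-2-[(2E)-pent-2-en-4-yn-1-yl]-6-(TBS-oxy)oxocane
Conditions: Me3SiCHN2, LiN(i-Pr)2, THF, −78 → 0 °C
Reagents that add atoms: (trimethylsilyl)diazomethane, C[Si](C)(C)C=[N+]=[N-]
Why: Colvin rearrangement: lithiated trimethylsilyldiazomethane adds to the aldehyde, Peterson elimination and loss of N2 give an alkylidene carbene, and its 1,2-hydrogen shift delivers the terminal alkyne with the E alkene retained.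

Step 15
Reactants: 26 silyl ether
Product: 27 (2S,3S,5S,6S,8R)-8-[(1R)-1-bromopropyl]-3,5-dichloro-2-[(2E)-pent-2-en-4-yn-1-yl]oxocan-6-ol
Conditions: HF·pyridine, THF, 0 °C → rt
Reagents that add atoms: none
Why: Acidic fluoride desilylation removes the secondary silyl ether without the basic conditions that could close the trans chlorohydrin to an epoxide or eliminate a halide.

Step 16
Reactants: 27 alcohol
Product: 28 (2S,3S,5S,6S,8R)-8-[(1R)-1-bromopropyl]-3,5-dichloro-2-[(2E)-pent-2-en-4-yn-1-yl]oxocan-6-yl acetate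
Conditions: Ac2O, pyridine, DMAP (cat.), CH2Cl2, 0 °C → rt
Reagents that add atoms: acetic anhydride, CC(=O)OC(C)=O
Why: Pyridine/DMAP-catalysed acylation of the secondary alcohol gives the acetate with retention at C10, completing the target.

## Compound list

1 | 2-deoxy-D-ribose | O=CC[C@H](O)[C@H](O)CO | starting material
2 | 2-deoxy-D-ribono-1,4-lactone | O=C1C[C@H](O)[C@@H](CO)O1 | intermediate
3 | (4S,5R)-4-(TBS-oxy)-5-[(TBS-oxy)methyl]oxolan-2-one | O=C1C[C@H](O[Si](C)(C)C(C)(C)C)[C@@H](CO[Si](C)(C)C(C)(C)C)O1 | intermediate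
4 | (4S,5R)-4-(TBS-oxy)-5-[(TBS-oxy)methyl]oxolan-2-ol | OC1C[C@H](O[Si](C)(C)C(C)(C)C)[C@@H](CO[Si](C)(C)C(C)(C)C)O1 | intermediate
5 | propyl(triphenyl)phosphonium bromide | CCC[P+](c1ccccc1)(c1ccccc1)c1ccccc1.[Br-] | starting material
6 | (2R,3S,5Z)-1,3-bis(TBS-oxy)oct-5-en-2-ol | CC/C=C\C[C@H](O[Si](C)(C)C(C)(C)C)[C@H](O)CO[Si](C)(C)C(C)(C)C | intermediate
7 | (2,6-dichlorophenyl)methanol | OCc1c(Cl)cccc1Cl | starting material
8 | trichloroacetonitrile | N#CC(Cl)(Cl)Cl | starting material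
9 | (2,6-dichlorophenyl)methyl 2,2,2-trichloroethanimidate | N=C(OCc1c(Cl)cccc1Cl)C(Cl)(Cl)Cl | intermediate
10 | (2R,3S,5Z)-1,3-bis(TBS-oxy)-2-(DCB-oxy)oct-5-ene | CC/C=C\C[C@H](O[Si](C)(C)C(C)(C)C)[C@H](OCc1c(Cl)cccc1Cl)CO[Si](C)(C)C(C)(C)C | intermediate
11 | (2R,3S,5R)-5-[(1R)-1-bromopropyl]-1-DCB-3-(TBS-oxy)-2-[(TBS-oxy)methyl]oxolan-1-ium succinimidate | CC[C@@H](Br)[C@H]1C[C@H](O[Si](C)(C)C(C)(C)C)[C@@H](CO[Si](C)(C)C(C)(C)C)[O+]1Cc1c(Cl)cccc1Cl.O=C1CCC(=O)[N-]1 | intermediate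
12 | (2R,3S,5R)-5-[(1R)-1-bromopropyl]-3-(TBS-oxy)-2-[(TBS-oxy)methyl]oxolane | CC[C@@H](Br)[C@H]1C[C@H](O[Si](C)(C)C(C)(C)C)[C@@H](CO[Si](C)(C)C(C)(C)C)O1 | intermediate
13 | [(2R,3S,5R)-5-[(1R)-1-bromopropyl]-3-(TBS-oxy)oxolan-2-yl]methanol | CC[C@@H](Br)[C@H]1C[C@H](O[Si](C)(C)C(C)(C)C)[C@@H](CO)O1 | intermediate
14 | acetonitrile | CC#N | starting material
15 | [(2R,3S,5R)-5-[(1R)-1-bromopropyl]-3-(TBS-oxy)oxolan-2-yl]methyl trifluoromethanesulfonate | CC[C@@H](Br)[C@H]1C[C@H](O[Si](C)(C)C(C)(C)C)[C@@H](COS(=O)(=O)C(F)(F)F)O1 | intermediate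
16 | 3-[(2R,3S,5R)-5-[(1R)-1-bromopropyl]-3-(TBS-oxy)oxolan-2-yl]propanenitrile | CC[C@@H](Br)[C@H]1C[C@H](O[Si](C)(C)C(C)(C)C)[C@@H](CCC#N)O1 | intermediate
17 | 3-[(2R,3S,5R)-5-[(1R)-1-bromopropyl]-3-(TBS-oxy)oxolan-2-yl]propanal | CC[C@@H](Br)[C@H]1C[C@H](O[Si](C)(C)C(C)(C)C)[C@@H](CCC=O)O1 | intermediate
18 | (−)-B-allyldiisopinocampheylborane | C=CCB([C@H]1C[C@H]2C[C@@H]([C@@H]1C)C2(C)C)[C@H]1C[C@H]2C[C@@H]([C@@H]1C)C2(C)C | starting material
19 | (2S)-2-chloro-3-[(2R,3S,5R)-5-[(1R)-1-bromopropyl]-3-(TBS-oxy)oxolan-2-yl]propanal | CC[C@@H](Br)[C@H]1C[C@H](O[Si](C)(C)C(C)(C)C)[C@@H](C[C@H](Cl)C=O)O1 | intermediate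
20 | (2S,3R)-1-[(2R,3S,5R)-5-[(1R)-1-bromopropyl]-3-(TBS-oxy)oxolan-2-yl]-2-chlorohex-5-en-3-ol | CC[C@@H](Br)[C@H]1C[C@H](O[Si](C)(C)C(C)(C)C)[C@@H](C[C@H](Cl)[C@H](O)CC=C)O1 | intermediate
21 | (2S,3R)-1-[(2R,3S,5R)-5-[(1R)-1-bromopropyl]-3-(TBS-oxy)oxolan-2-yl]-2-chlorohex-5-en-3-yl trifluoromethanesulfonate | CC[C@@H](Br)[C@H]1C[C@H](O[Si](C)(C)C(C)(C)C)[C@@H](C[C@H](Cl)[C@H](OS(=O)(=O)C(F)(F)F)CC=C)O1 | intermediate
22 | (2R,4S,5R,7S,8S)-2-[(1R)-1-bromopropyl]-7-chloro-8-(prop-2-en-1-yl)-4-(TBS-oxy)-1-oxoniabicyclo[3.3.0]octane trifluoromethanesulfonate | CC[C@@H](Br)[C@H]1C[C@H](O[Si](C)(C)C(C)(C)C)[C@H]2C[C@H](Cl)[C@H](CC=C)[O+]12.[O-]S(=O)(=O)C(F)(F)F | intermediate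
23 | (2S,3S,5S,6S,8R)-8-[(1R)-1-bromopropyl]-3,5-dichloro-2-(prop-2-en-1-yl)-6-(TBS-oxy)oxocane | C=CC[C@@H]1O[C@@H]([C@H](Br)CC)C[C@H](O[Si](C)(C)C(C)(C)C)[C@@H](Cl)C[C@@H]1Cl | intermediate
24 | (E)-but-2-enal | C/C=C/C=O | starting material
25 | (2E)-4-[(2S,3S,5S,6S,8R)-8-[(1R)-1-bromopropyl]-3,5-dichloro-6-(TBS-oxy)oxocan-2-yl]but-2-enal | O=C/C=C/C[C@@H]1O[C@@H]([C@H](Br)CC)C[C@H](O[Si](C)(C)C(C)(C)C)[C@@H](Cl)C[C@@H]1Cl | intermediate
26 | (2S,3S,5S,6S,8R)-8-[(1R)-1-bromopropyl]-3,5-dichloro-2-[(2E)-pent-2-en-4-yn-1-yl]-6-(TBS-oxy)oxocane | C#C/C=C/C[C@@H]1O[C@@H]([C@H](Br)CC)C[C@H](O[Si](C)(C)C(C)(C)C)[C@@H](Cl)C[C@@H]1Cl | intermediate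
27 | (2S,3S,5S,6S,8R)-8-[(1R)-1-bromopropyl]-3,5-dichloro-2-[(2E)-pent-2-en-4-yn-1-yl]oxocan-6-ol | C#C/C=C/C[C@@H]1O[C@@H]([C@H](Br)CC)C[C@H](O)[C@@H](Cl)C[C@@H]1Cl | intermediate
28 | (2S,3S,5S,6S,8R)-8-[(1R)-1-bromopropyl]-3,5-dichloro-2-[(2E)-pent-2-en-4-yn-1-yl]oxocan-6-yl acetate | C#C/C=C/C[C@@H]1O[C@@H]([C@H](Br)CC)C[C@H](OC(C)=O)[C@@H](Cl)C[C@@H]1Cl | target

## Step count and risk

Total step count: 16. Longest linear sequence: 15 steps (steps 1–4 and 6–16; step 5 is a one-step side branch).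

Steps most likely to fail:

**Step 12 (ring expansion).** The oxonium ion 22 can also be opened by chloride at C6 or C12, which gives oxolane chlorides instead of the oxocane. The C10 silyl ether oxygen could also compete with the ring oxygen for the C6 triflate. The fallback installs the C9 chloride before any ring exists and closes the oxocane last. It sets out from 6 and comes back at 23.
- Appel chlorination of 6 (PPh3, CCl4, 60 °C, inversion at C9) gives (2S,3S,5Z)-1,3-bis(TBS-oxy)-2-chlorooct-5-ene F8.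
- Selective primary desilylation as in step 8 gives (2S,3S,5Z)-3-(TBS-oxy)-2-chlorooct-5-en-1-ol F9.
- Triflation gives (2S,3S,5Z)-3-(TBS-oxy)-2-chlorooct-5-en-1-yl trifluoromethanesulfonate F10, and LiCH2CN then gives (4S,5S,7Z)-5-(TBS-oxy)-4-chlorodec-7-enenitrile F11.
- i-Bu2AlH gives (4S,5S,7Z)-5-(TBS-oxy)-4-chlorodec-7-enal F12.
- The step 11 chlorination gives (2S,4S,5S,7Z)-5-(TBS-oxy)-2,4-dichlorodec-7-enal F13. Allylation with B-allyldiisopinocampheylborane (the enantiomer chosen for the required face) gives the syn chlorohydrin (4S,5S,7S,8S,10Z)-8-(TBS-oxy)-5,7-dichlorotrideca-1,10-dien-4-ol F14.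
- Direct 8-exo bromoetherification of F14 with Et2SBr·SbCl5Br in MeNO2 at −25 °C (C6 hydroxyl onto C12 of the more electron-rich Z-alkene, anti addition) gives 23. This closure is not face-controlled, so 23 must be separated from its (12S,13S) isomer.

**Step 7 (bromoetherification).** The 2,5-cis selectivity and the debenzylation are precedented mainly for iodine, and the trans oxolane may form. The fallback replaces halocyclisation by an osmium-mediated oxidative cyclisation. It sets out from 6 and comes back at 12.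
- Selective primary desilylation of 6 (CF3CO2H/H2O/THF, 0 °C) gives (2R,3S,5Z)-3-(TBS-oxy)oct-5-ene-1,2-diol F1.
- OsO4 (5 mol %), Me3NO and CF3CO2H in CH2Cl2 effect oxidative cyclisation. The osmate ester of the 1,2-diol adds syn across the Z-alkene, which enforces the 2,5-cis ring and gives (1S)-1-[(2R,4S,5R)-4-(TBS-oxy)-5-(hydroxymethyl)oxolan-2-yl]propan-1-ol F2.
- Primary-selective silylation (TBSCl, imidazole, 0 °C) gives (1S)-1-[(2R,4S,5R)-4-(TBS-oxy)-5-[(TBS-oxy)methyl]oxolan-2-yl]propan-1-ol F3.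
- CBr4 and P(n-C8H17)3 in toluene at 70 °C convert the C13 alcohol into the bromide with inversion, giving 12.

**Step 11 (α-chlorination and allylation).** The catalyst may control C7 poorly next to the chiral oxolane, and the α-chloroaldehyde 19 can epimerise before allylation. The fallback sets C7 with a covalent auxiliary on an isolable imide. It sets out from 17 and comes back at 19.
- Pinnick oxidation of 17 (NaClO2, NaH2PO4, 2-methylbut-2-ene) gives 3-[(2R,3S,5R)-5-[(1R)-1-bromopropyl]-3-(TBS-oxy)oxolan-2-yl]propanoic acid F4.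
- Pivaloyl chloride/Et3N, then the lithium salt (n-BuLi) of (S)-4-benzyl-1,3-oxazolidin-2-one, gives the N-acyl oxazolidinone (4S)-4-benzyl-3-{3-[(2R,3S,5R)-5-[(1R)-1-bromopropyl]-3-(TBS-oxy)oxolan-2-yl]propanoyl}-1,3-oxazolidin-2-one F5.
- NaN(SiMe3)2 then NCS in THF at −78 °C chlorinates the Z-enolate on the face away from the benzyl group to give the (2S)-2-chloro imide (4S)-4-benzyl-3-{(2S)-2-chloro-3-[(2R,3S,5R)-5-[(1R)-1-bromopropyl]-3-(TBS-oxy)oxolan-2-yl]propanoyl}-1,3-oxazolidin-2-one F6.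
- LiBH4 in Et2O/MeOH removes the auxiliary and gives (2S)-2-chloro-3-[(2R,3S,5R)-5-[(1R)-1-bromopropyl]-3-(TBS-oxy)oxolan-2-yl]propan-1-ol F7.
- Dess–Martin oxidation gives 19, which is allylated with 18 as in step 11.

Further compounds

F1 | step 7 | (2R,3S,5Z)-3-(TBS-oxy)oct-5-ene-1,2-diol | CC/C=C\C[C@H](O[Si](C)(C)C(C)(C)C)[C@H](O)CO
F2 | step 7 | (1S)-1-[(2R,4S,5R)-4-(TBS-oxy)-5-(hydroxymethyl)oxolan-2-yl]propan-1-ol | CC[C@H](O)[C@H]1C[C@H](O[Si](C)(C)C(C)(C)C)[C@@H](CO)O1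
F3 | step 7 | (1S)-1-[(2R,4S,5R)-4-(TBS-oxy)-5-[(TBS-oxy)methyl]oxolan-2-yl]propan-1-ol | CC[C@H](O)[C@H]1C[C@H](O[Si](C)(C)C(C)(C)C)[C@@H](CO[Si](C)(C)C(C)(C)C)O1
F4 | step 11 | 3-[(2R,3S,5R)-5-[(1R)-1-bromopropyl]-3-(TBS-oxy)oxolan-2-yl]propanoic acid | CC[C@@H](Br)[C@H]1C[C@H](O[Si](C)(C)C(C)(C)C)[C@@H](CCC(=O)O)O1
F5 | step 11 | (4S)-4-benzyl-3-{3-[(2R,3S,5R)-5-[(1R)-1-bromopropyl]-3-(TBS-oxy)oxolan-2-yl]propanoyl}-1,3-oxazolidin-2-one | CC[C@@H](Br)[C@H]1C[C@H](O[Si](C)(C)C(C)(C)C)[C@@H](CCC(=O)N2[C@@H](Cc3ccccc3)COC2=O)O1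
F6 | step 11 | (4S)-4-benzyl-3-{(2S)-2-chloro-3-[(2R,3S,5R)-5-[(1R)-1-bromopropyl]-3-(TBS-oxy)oxolan-2-yl]propanoyl}-1,3-oxazolidin-2-one | CC[C@@H](Br)[C@H]1C[C@H](O[Si](C)(C)C(C)(C)C)[C@@H](C[C@H](Cl)C(=O)N2[C@@H](Cc3ccccc3)COC2=O)O1
F7 | step 11 | (2S)-2-chloro-3-[(2R,3S,5R)-5-[(1R)-1-bromopropyl]-3-(TBS-oxy)oxolan-2-yl]propan-1-ol | CC[C@@H](Br)[C@H]1C[C@H](O[Si](C)(C)C(C)(C)C)[C@@H](C[C@H](Cl)CO)O1
F8 | step 12 | (2S,3S,5Z)-1,3-bis(TBS-oxy)-2-chlorooct-5-ene | CC/C=C\C[C@H](O[Si](C)(C)C(C)(C)C)[C@@H](Cl)CO[Si](C)(C)C(C)(C)C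
F9 | step 12 | (2S,3S,5Z)-3-(TBS-oxy)-2-chlorooct-5-en-1-ol | CC/C=C\C[C@H](O[Si](C)(C)C(C)(C)C)[C@@H](Cl)CO
F10 | step 12 | (2S,3S,5Z)-3-(TBS-oxy)-2-chlorooct-5-en-1-yl trifluoromethanesulfonate | CC/C=C\C[C@H](O[Si](C)(C)C(C)(C)C)[C@@H](Cl)COS(=O)(=O)C(F)(F)F
F11 | step 12 | (4S,5S,7Z)-5-(TBS-oxy)-4-chlorodec-7-enenitrile | CC/C=C\C[C@H](O[Si](C)(C)C(C)(C)C)[C@@H](Cl)CCC#N
F12 | step 12 | (4S,5S,7Z)-5-(TBS-oxy)-4-chlorodec-7-enal | CC/C=C\C[C@H](O[Si](C)(C)C(C)(C)C)[C@@H](Cl)CCC=O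
F13 | step 12 | (2S,4S,5S,7Z)-5-(TBS-oxy)-2,4-dichlorodec-7-enal | CC/C=C\C[C@H](O[Si](C)(C)C(C)(C)C)[C@@H](Cl)C[C@H](Cl)C=O
F14 | step 12 | (4S,5S,7S,8S,10Z)-8-(TBS-oxy)-5,7-dichlorotrideca-1,10-dien-4-ol | CC/C=C\C[C@H](O[Si](C)(C)C(C)(C)C)[C@@H](Cl)C[C@H](Cl)[C@@H](O)CC=C
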